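If a product ratio is wanted before one of its two partners has entered solution, I reckon it on logarithmic axes.

| setting | zeta | flask |
|---|---|---|
| starting material | 0.30 M | 0.30 M |
| second nucleophile | 0.33 M | 0.330 M |
| solid first nucleophile | 0.60 M | 0.600 M |
| capture agent | 0.090 M | 0.0900 M |
| remark | the very flask that is asked about, followed so far |  |
| time |  | 1.5 h |

zeta run (percent of the starting material charged)

| time / min | other capture product / % | target / % |
|---|---|---|
| 2.00 | 15 | 11 |
| 4.00 | 22 | 23 |
| 8.00 | 28 | 45 |
| 15.0 | 34 | 60 |
| 25.0 | 37 | 63 |

(readings scatter by 1.5 percentage points)

- what was read earlier has a scatter of 1.5 percentage points, one standard deviation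
- at the start none of the solid first nucleophile is in solution

- ratio of other capture product to target at 12 s
- ratio of other capture product to target at 4.0 min
- ratio of other capture product to target at 1.5 h

I assume that the target forms from dissolved first nucleophile and the other capture product from second nucleophile, in competition. Let r be the amount of other capture product over target so far, a cumulative selectivity. The zeta readings give r = 1.36 at 2.00 min and 0.957 at 4.00 min, so I commit to that second reading for the middle time. At 25.0 min r is 0.587 and the products sum to 100% of the charge, so, taking them as stable, I commit to that value for the latest time.

The hard question is 12 s, ten times earlier than the first reading. Dissolved first nucleophile starts from zero and, like a first-order lag, rises at most in proportion to time. So, with second nucleophile taken as steady, log10 r climbs at most one unit per decade going back, which from the scattered first reading puts an upper bound near 13.6. Between the first two readings r falls by 0.512 per decade, read from values with a scatter of 1.5 percentage points. A lag steepens towards the start, so I put the lower bound near 4.43. By hand I go no further than the middle in logarithms: the log slope n, the fall of log10 r per decade of time, is 0.756, which gives r = 7.77.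

The forecast gives 1.8, 0.95 and 0.59 at 12 s, 4.0 min and 1.5 h, saying that the ratio “should hold near this value at 12 s”. Its first value lies outside my bracket, lower than the bound from below.

The flask gives 6.86, 0.894 and 0.581 at those times.

    starting material ⇌ open intermediate (K = 0.150, k = 0.00286 s⁻¹)
    first nucleophile + open intermediate → target (k = 2.86 M⁻¹ s⁻¹)
    second nucleophile + open intermediate → other capture product (k = 0.868 M⁻¹ s⁻¹)
    solid first nucleophile ⇌ first nucleophile, rate k4*(cs4 - [first nucleophile]) while solid is left; crystals form when [first nucleophile] > cs4 (solubility = 0.220 M, k = 0.0101 s⁻¹)
    open intermediate + capture agent → trapped intermediate (k = 0.0349 M⁻¹ s⁻¹)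

In this flask the solid first nucleophile goes into solution with time constant 1/k4 = 99.0 s, longer than 12 s and shorter than 4.0 min. Between those two times r falls with log slope 0.680, against my n of 0.756. In the neighbour flask with 0.56 M of second nucleophile, my n carried back from its 1.47 at 4.0 min gives 14.2 at 12 s, and that neighbour stands at 12.0.

The runs were generated by integration with constants of no real substance; scatter was added.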